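**Plan**
1. Retrosynthesis: ring B (the quinone) is taken back to its hydroquinone, and the hydroquinone oxygen on C2' is re-joined to chroman C4 to give a cis-pterocarpan. This is cut at C3–C1' and C4–O into a 2H-chromene and a methoxyquinone.
2. Enabling feature: chroman C3 carries quinone carbon C1', whose neighbour C2' bears a carbonyl oxygen. This C3–C1'–C2'–O array is what the C3=C4 bond of a 2H-chromene leaves after adding across the C=C–C=O unit of a quinone with one free ring carbon.
3. Further cuts: C4–C4a of the chromene (alkyne hydroarylation) and O1–C2 (O-propargylation). The quinone comes from 1,2,3,4-tetramethoxybenzene by C–H hydroxylation and oxidative demethylation.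
4. Forward: ring C (pyran) is closed onto ring A first and the quinone is made separately. The key step joins the two and closes a temporary dihydrofuran ring, hydrogenolysis reopens it, and oxidation restores ring B as the quinone.
5. Stereochemistry: C3 (S) is set in the key step by a chiral titanium TADDOLate. The second centre formed there (C4) is cis by ring constraint and is erased by the hydrogenolysis.

Key step: step 6

**Assumptions and conventions**
- The (4R,5R)-TADDOLate is taken to favour the (6aS,11aS) adduct. If the first run shows the opposite sense, the (4S,5S)-diol is used and nothing else changes.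
- 1,2,3,4-Tetramethoxybenzene is taken as a purchasable starting material.
- TADDOL = 2,2-dimethyl-α,α,α′,α′-tetraphenyl-1,3-dioxolane-4,5-dimethanol.
- Chroman atoms are O1, C2, C3, C4, C4a, C5–C8, C8a. Pterocarpan locants follow the usual 6a/11a numbering. Quinone 11 is numbered as in its name, so C6 is its only ring carbon bearing hydrogen.

**Route**

Step 1
Reactants: 1 2,3,4-trimethoxybenzaldehyde
Product: 3 2,3,4-trimethoxyphenol, via aryl formate 2 (not isolated)
Conditions: 30% aq H2O2, H2SO4 (cat.), MeOH, rt
Reagents that add atoms: hydrogen peroxide, OO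
Why: Acid-catalysed Dakin oxidation (Baeyer–Villiger type), in which the aryl group, made migration-prone by its ortho and para methoxy groups, shifts to oxygen in the peroxide adduct to give formate 2, which methanol cleaves in the same flask.

Step 2
Reactants: 3 2,3,4-trimethoxyphenol; 4 propargyl bromide
Product: 5 1,2,3-trimethoxy-4-(prop-2-yn-1-yloxy)benzene
Conditions: K2CO3, acetone, reflux
Reagents that add atoms: none
Why: Williamson ether synthesis, in which the phenoxide displaces bromide from the unhindered propargylic carbon (SN2).

Step 3
Reactants: 5 1,2,3-trimethoxy-4-(prop-2-yn-1-yloxy)benzene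
Product: 6 6,7,8-trimethoxy-2H-chromene
Conditions: Ph3PAuNTf2 (2 mol %), CH2Cl2, rt
Reagents that add atoms: none
Why: Monovalent-gold π-activation of the terminal alkyne triggers a 6-endo-dig intramolecular hydroarylation (Friedel–Crafts type) at the only free ortho carbon, which is para to a methoxy group, and protodeauration releases the 2H-chromene.

Step 4
Reactants: 7 1,2,3,4-tetramethoxybenzene
Product: 10 2,3,4,5-tetramethoxyphenol, via aryllithium 8 (not isolated), via lithium aryltrimethoxyborate 9 (not isolated)
Conditions: n-BuLi, TMEDA, THF, 0 °C; B(OMe)3, −78 °C → rt; then AcOH, 30% aq H2O2, 0 °C → rt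
Reagents that add atoms: hydrogen peroxide, OO
Why: Directed ortho-lithiation next to a methoxy group (the two free positions are equivalent), trapping as the borate and oxidative 1,2-shift of the aryl group from boron to oxygen should give the phenol (lithiation–borylation–oxidation).

Step 5
Reactants: 10 2,3,4,5-tetramethoxyphenol
Product: 11 2,3,5-trimethoxy-1,4-benzoquinone
Conditions: PhI(OAc)2, MeCN–H2O (2:1), 0 °C
Reagents that add atoms: water, O
Why: Hypervalent-iodine oxidation of a para-methoxyphenol, in which water adds at the para carbon of the oxidised phenol and the hemiketal loses methanol to give the para-quinone (oxidative demethylation).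

Step 6
Reactants: 6 6,7,8-trimethoxy-2H-chromene; 11 2,3,5-trimethoxy-1,4-benzoquinone
Product: 12 (6aS,11aS)-2,3,4,7,9,10-hexamethoxy-6a,11a-dihydro-6H-benzofuro[3,2-c]chromen-8-ol (cis-pterocarpan phenol)
Conditions: Cl2Ti[(4R,5R)-TADDOLate] (2.2 equiv; from TiCl4, Ti(OiPr)4 and (4R,5R)-TADDOL 1:1:2, CH2Cl2, rt), 11, −78 °C; then 6 (1.3 equiv), −78 → −20 °C; H2O
Reagents that add atoms: none
Why: Tetravalent titanium chelates the C4 carbonyl and a neighbouring methoxy oxygen of 11, so that C6 (later C1' of the target) becomes the β-carbon of a titanium-bound enone; the electron-rich C3=C4 bond of 6 attacks it through C3 and leaves a C4 benzylic cation stabilised by O1 and the para 7-methoxy group. The C1 carbonyl oxygen of the quinone then captures this cation in a 5-exo-trig closure of the dihydrofuran ring, and loss of the former C6 proton aromatises ring B to the titanium phenoxide of 12. The closest known reaction type is the titanium-promoted formal (3+2) cycloaddition of 2H-chromenes and styrenes with 2-alkoxy-1,4-benzoquinones, including its TADDOLate-mediated enantioselective variant that gives cis-pterocarpans. C6a is controlled by the chiral diolate on titanium, which blocks one face of the bound quinone and so fixes which enantiotopic face of the chromene alkene bonds; C11a is controlled by C6a, because a five-membered ring fused across C6a–C11a of the pyran can only close cis. The step needs regioselectivity at both partners and enantioface selectivity: the single free quinone carbon and the one-sided polarity of the chromene (cation only at C4) secure the first, the TADDOLate the second. More than two equivalents of the titanium complex are used because C6 is flanked by a methoxy-bearing carbon and is less electrophilic than in the usual quinone partners.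

Step 7
Reactants: 12 cis-pterocarpan phenol
Product: 14 2,3,5-trimethoxy-6-[(3S)-6,7,8-trimethoxy-3,4-dihydro-2H-chromen-3-yl]-1,4-benzoquinone (target), via hydroquinone isoflavan 13 (not isolated)
Conditions: H2 (3 atm), 10% Pd/C, EtOAc–EtOH, rt; filter under Ar, concentrate; then Ag2O, Na2SO4, Et2O, rt
Reagents that add atoms: none
Why: Catalytic hydrogenolysis cleaves the one benzylic C–O bond (C11a–O11, the standard pterocarpan-to-isoflavan opening) without touching C6a, so (6aS) becomes (3S), and Ag2O then dehydrogenates the electron-rich hydroquinone 13 to the para-quinone.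

**Compound list**
1 | 2,3,4-trimethoxybenzaldehyde | COc1ccc(C=O)c(OC)c1OC | starting material
2 | 2,3,4-trimethoxyphenyl formate (not isolated) | COc1ccc(OC=O)c(OC)c1OC | intermediate
3 | 2,3,4-trimethoxyphenol | COc1ccc(O)c(OC)c1OC | intermediate
4 | propargyl bromide (3-bromoprop-1-yne) | BrCC#C | starting material
5 | 1,2,3-trimethoxy-4-(prop-2-yn-1-yloxy)benzene | COc1ccc(OCC#C)c(OC)c1OC | intermediate
6 | 6,7,8-trimethoxy-2H-chromene | COc1cc2C=CCOc2c(OC)c1OC | intermediate
7 | 1,2,3,4-tetramethoxybenzene | COc1ccc(OC)c(OC)c1OC | starting material
8 | (2,3,4,5-tetramethoxyphenyl)lithium (not isolated) | [Li]c1cc(OC)c(OC)c(OC)c1OC | intermediate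
9 | lithium trimethoxy(2,3,4,5-tetramethoxyphenyl)borate (not isolated) | [Li+].CO[B-](OC)(OC)c1cc(OC)c(OC)c(OC)c1OC | intermediate
10 | 2,3,4,5-tetramethoxyphenol | COc1cc(O)c(OC)c(OC)c1OC | intermediate
11 | 2,3,5-trimethoxy-1,4-benzoquinone | COC1=CC(=O)C(OC)=C(OC)C1=O | intermediate
12 | (6aS,11aS)-2,3,4,7,9,10-hexamethoxy-6a,11a-dihydro-6H-benzofuro[3,2-c]chromen-8-ol | COc1c(O)c(OC)c(OC)c5c1[C@H]2COc3c(cc(OC)c(OC)c3OC)[C@H]2O5 | intermediate
13 | 2-[(3S)-6,7,8-trimethoxy-3,4-dihydro-2H-chromen-3-yl]-3,5,6-trimethoxybenzene-1,4-diol (not isolated) | COc1c(O)c(OC)c(OC)c(O)c1[C@H]2COc3c(cc(OC)c(OC)c3OC)C2 | intermediate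
14 | 2,3,5-trimethoxy-6-[(3S)-6,7,8-trimethoxy-3,4-dihydro-2H-chromen-3-yl]cyclohexa-2,5-diene-1,4-dione | COC1=C(OC)C(=O)C([C@H]2COc3c(cc(OC)c(OC)c3OC)C2)=C(OC)C1=O | target

**Summary**
Total step count: 7.
Longest linear sequence: 5 steps (steps 1, 2, 3, 6, 7 from aldehyde 1); the quinone branch from 7 is 4 steps (4, 5, 6, 7).

**Steps most likely to fail**

Step 6. The chromene may not bond to C6 of 11, which is the electron-rich terminus of an enol ether and is flanked on both sides, or it may attack a methoxy-bearing carbon with loss of methanol. Facial selectivity may also be lower than with simpler quinones; the enantiomeric purity of 12 would be checked by chiral HPLC and recrystallisation tried for enrichment. The fallback sets out from phenol 3 and chromene 6 and returns at 12. Phenol 3 is oxidised with PhI(OAc)2 in aqueous MeCN (the reaction of step 5) to 2,3-dimethoxy-1,4-benzoquinone F1, whose C5=C6 bond is unsubstituted. The same titanium TADDOLate cycloaddition of 6 with F1, now in the regiochemical mode established for alkoxyquinones, should give (6aS,11aS)-2,3,4,9,10-pentamethoxy-6a,11a-dihydro-6H-benzofuro[3,2-c]chromen-8-ol F2. NBS in CH2Cl2 at −78 °C should brominate F2 at C7, the only free position ortho to the phenol, to give (6aS,11aS)-7-bromo-2,3,4,9,10-pentamethoxy-6a,11a-dihydro-6H-benzofuro[3,2-c]chromen-8-ol F3. Copper-mediated methoxylation (NaOMe, CuBr, MeOH–DMF, 110 °C) then replaces bromine by methoxy and gives 12.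

Step 7. Hydrogenolysis may be slow at this hindered, electron-rich benzylic ether. Forcing it with acid or heat invites ionisation at C11a, loss of H-6a and re-hydrogenation of the resulting alkene, which would erode the C3 configuration. The air-sensitive hydroquinone may also degrade before it is oxidised. The fallback sets out from 12 and returns at 14. The phenol is methylated (MeI, K2CO3, acetone) to (6aS,11aS)-2,3,4,7,8,9,10-heptamethoxy-6a,11a-dihydro-6H-benzofuro[3,2-c]chromene F4. The benzylic C–O bond is then cleaved by electron transfer under basic conditions (Li, 2.2 equiv, NH3–THF, −78 °C, then NH4Cl), where no cation can form and the limited lithium should spare the aryl methoxy groups. This gives the air-stable 2,3,4,5-tetramethoxy-6-[(3S)-6,7,8-trimethoxy-3,4-dihydro-2H-chromen-3-yl]phenol F5. PhI(OAc)2 in aqueous MeCN at 0 °C, a phenol-selective oxidant that leaves ring A alone, converts this para-methoxyphenol into quinone 14 as in step 5.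

Step 3. The cationic gold catalyst or traces of acid may dimerise the electron-rich chromene as it forms, or the catalyst may be deactivated before conversion is complete. The fallback sets out from phenol 3 and returns at 6. Ortho-formylation of 3 (MgCl2, Et3N, paraformaldehyde, MeCN, reflux) gives 2-hydroxy-3,4,5-trimethoxybenzaldehyde F6. With vinyltriphenylphosphonium bromide and K2CO3 in hot dioxane, oxa-Michael addition of the phenoxide and intramolecular Wittig olefination (Schweizer chromene synthesis) close the pyran ring and give 6.

**Further compounds**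
F1 | step 6 | 2,3-dimethoxy-1,4-benzoquinone | COC1=C(OC)C(=O)C=CC1=O
F2 | step 6 | (6aS,11aS)-2,3,4,9,10-pentamethoxy-6a,11a-dihydro-6H-benzofuro[3,2-c]chromen-8-ol | c1c(O)c(OC)c(OC)c5c1[C@H]2COc3c(cc(OC)c(OC)c3OC)[C@H]2O5
F3 | step 6 | (6aS,11aS)-7-bromo-2,3,4,9,10-pentamethoxy-6a,11a-dihydro-6H-benzofuro[3,2-c]chromen-8-ol | Brc1c(O)c(OC)c(OC)c5c1[C@H]2COc3c(cc(OC)c(OC)c3OC)[C@H]2O5
F4 | step 7 | (6aS,11aS)-2,3,4,7,8,9,10-heptamethoxy-6a,11a-dihydro-6H-benzofuro[3,2-c]chromene | COc1c(OC)c(OC)c(OC)c5c1[C@H]2COc3c(cc(OC)c(OC)c3OC)[C@H]2O5
F5 | step 7 | 2,3,4,5-tetramethoxy-6-[(3S)-6,7,8-trimethoxy-3,4-dihydro-2H-chromen-3-yl]phenol | COc1c(OC)c(OC)c(OC)c(O)c1[C@H]2COc3c(cc(OC)c(OC)c3OC)C2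
F6 | step 3 | 2-hydroxy-3,4,5-trimethoxybenzaldehyde | COc1cc(C=O)c(O)c(OC)c1OC
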